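**Plan**

1. Numbering: indane C1 is the alkylidene carbon, C2 carries the 3,5-dihydroxyphenyl group, C3 the 4-hydroxyphenyl group; ring A is the resorcinol ring fused to the indane. Retrosynthesis cuts the eight O–methyl bonds, then the exocyclic C1=CH bond (SO2 extrusion from an indan-1-yl benzyl sulfone), then the C1–S bond together with the ring bond C2–C3. This opens the indane to a triaryl carbinol and a dihydrobenzofuranylmethanethiol; the dihydrobenzofuran is cut at its own C2–C3 bond (carbene C–H insertion).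
2. Feature used: C3 is doubly benzylic, para to the oxygen of its aryl group and ortho/para to the C4 and C6 oxygens of ring A, so it is an excellent cation site. With the C3a–C7a π bond of ring A and an E-stilbene bond C1=C2 it forms a pentadienyl cation. Conrotatory 4π closure makes C2–C3 and moves the charge to C1, the carbon that must carry sulfur for the later alkene.
3. Forward: Horner–Wadsworth–Emmons stilbene and aryllithium addition give the carbinol (steps 1–2). The dihydrobenzofuran ring is closed by a donor/donor dirhodium carbene C–H insertion and carried to the thiol (steps 3–9). Carbinol and thiol are joined while the five-membered ring of the indane closes (step 10). Sulfone formation, Ramberg–Bäcklund extrusion and BBr3 finish the route (steps 11–13).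
4. Stereochemistry: indane C2/C3 trans from conrotation of the E-alkene, absolute sense from a chiral Brønsted acid anion. Dihydrobenzofuran C3 comes from the chiral dirhodium catalyst, C2 from acid equilibration to trans. The E double bond (aryl away from the peri C7–H) comes from the Ramberg–Bäcklund step.

Key step: step 10

Assumption: the sense of induction of the chiral dirhodium carboxylate (step 5) and of the chiral phosphoramide (step 10) cannot be assigned in advance; in step 5 the antipode written is assumed to give the configuration drawn, and the mirror-image catalyst is taken otherwise. In step 10 the sense is to be established on the first run.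

**Route**

Step 1
Reactants: 1 2-bromo-3,5-dimethoxybenzaldehyde; 2 diethyl (3,5-dimethoxybenzyl)phosphonate
Product: 3 (E)-2-bromo-1-[2-(3,5-dimethoxyphenyl)ethenyl]-3,5-dimethoxybenzene
Conditions: KOt-Bu (1.1 equiv), THF, 0 → 25 °C
Reagents that add atoms: none
Why: Horner–Wadsworth–Emmons olefination of an aryl aldehyde with a benzylic phosphonate anion should give the E-stilbene, and the aryl bromide is inert to the base.

Step 2
Reactants: 3 (E)-2-bromo-1-[2-(3,5-dimethoxyphenyl)ethenyl]-3,5-dimethoxybenzene; 4 4-methoxybenzaldehyde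
Product: 6 racemic {2-[(E)-2-(3,5-dimethoxyphenyl)ethenyl]-4,6-dimethoxyphenyl}(4-methoxyphenyl)methanol, via aryllithium 5 (not isolated)
Conditions: n-BuLi (1.05 equiv), THF, −78 °C; then 4, −78 → 0 °C; H2O
Reagents that add atoms: none
Why: Bromine–lithium exchange at −78 °C outruns addition of n-BuLi to the stilbene, and 1,2-addition of the aryllithium to the non-enolisable aldehyde gives the carbinol, whose configuration is irrelevant because this carbon is ionised in step 10.

Step 3
Reactants: 7 5-bromo-2-hydroxybenzonitrile; 8 4-methoxybenzyl chloride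
Product: 9 5-bromo-2-[(4-methoxybenzyl)oxy]benzonitrile
Conditions: K2CO3 (1.5 equiv), DMF, 60 °C
Reagents that add atoms: none
Why: Williamson ether synthesis; the phenoxide, made more acidic by the ortho nitrile, displaces the benzylic chloride by SN2 at oxygen.

Step 4
Reactants: 9 5-bromo-2-[(4-methoxybenzyl)oxy]benzonitrile; 10 3,5-dimethoxyphenylmagnesium chloride (commercial THF solution)
Product: 12 {5-bromo-2-[(4-methoxybenzyl)oxy]phenyl}(3,5-dimethoxyphenyl)methanone hydrazone, via ketimine 11 (not isolated)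
Conditions: 10 (1.5 equiv), THF, 25 → 65 °C; MeOH, 0 °C; then N2H4·H2O (10 equiv), AcOH (0.2 equiv), EtOH, 80 °C
Reagents that add atoms: hydrazine (as hydrate), NN
Why: Grignard addition to a nitrile stops at the N-magnesio ketimine, and after methanolysis the N–H ketimine should exchange with hydrazine (transimination) to give the hydrazone directly.

Step 5
Reactants: 12 {5-bromo-2-[(4-methoxybenzyl)oxy]phenyl}(3,5-dimethoxyphenyl)methanone hydrazone
Product: 14 (2S,3R)-5-bromo-3-(3,5-dimethoxyphenyl)-2-(4-methoxyphenyl)-2,3-dihydro-1-benzofuran (cis), via diazo compound 13 (not isolated)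
Conditions: MnO2 (8 equiv), CH2Cl2, 0 °C; filtration; then Rh2(R-PTAD)4 (dirhodium tetrakis[(R)-(adamantan-1-yl)(phthalimido)acetate], 1 mol %), CH2Cl2, 0 °C
Reagents that add atoms: none
Why: MnO2 dehydrogenates the hydrazone to the diaryldiazomethane, and the donor/donor dirhodium carbene inserts into the activated benzylic ether C–H bond (1,5 C–H insertion closing the furan ring), the chiral carboxylate ligands fixing C3 and the insertion giving the 2,3-cis isomer usual for this reaction type.

Step 6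
Reactants: 14 (2S,3R)-5-bromo-3-(3,5-dimethoxyphenyl)-2-(4-methoxyphenyl)-2,3-dihydro-1-benzofuran
Product: 16 (2R,3R)-5-bromo-3-(3,5-dimethoxyphenyl)-2-(4-methoxyphenyl)-2,3-dihydro-1-benzofuran (trans), via ring-opened benzylic cation 15 (not isolated)
Conditions: CF3CO2H (10 equiv), CH2Cl2, −20 → 0 °C
Reagents that add atoms: none
Why: Acid-mediated epimerisation: reversible heterolysis of the C2–O bond to the 4-methoxybenzylic cation and 5-exo re-closure by the phenol should settle on the more stable trans isomer, C3 staying untouched as long as the low temperature suppresses proton loss from C3.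

Step 7
Reactants: 16 (2R,3R)-5-bromo-3-(3,5-dimethoxyphenyl)-2-(4-methoxyphenyl)-2,3-dihydro-1-benzofuran
Product: 19 [(2R,3R)-3-(3,5-dimethoxyphenyl)-2-(4-methoxyphenyl)-2,3-dihydro-1-benzofuran-5-yl]methanol, via aryllithium 17 (not isolated), via aldehyde 18 (not isolated)
Conditions: n-BuLi (1.05 equiv), THF, −78 °C; DMF (3 equiv), −78 → 0 °C; then MeOH, NaBH4 (1.5 equiv), 0 °C
Reagents that add atoms: N,N-dimethylformamide, CN(C)C=O
Why: Bromine–lithium exchange, formylation with DMF and borohydride reduction in one flask; exchange at −78 °C is faster than deprotonation of the ring C–H bonds, so the stereocentres are not involved.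

Step 8
Reactants: 19 [(2R,3R)-3-(3,5-dimethoxyphenyl)-2-(4-methoxyphenyl)-2,3-dihydro-1-benzofuran-5-yl]methanol
Product: 20 S-{[(2R,3R)-3-(3,5-dimethoxyphenyl)-2-(4-methoxyphenyl)-2,3-dihydro-1-benzofuran-5-yl]methyl} ethanethioate
Conditions: PPh3 (1.3 equiv), DIAD (1.3 equiv), AcSH (1.5 equiv), THF, 0 → 25 °C
Reagents that add atoms: thioacetic acid, CC(=O)S
Why: Mitsunobu thioesterification of a primary benzylic alcohol with the sufficiently acidic thioacetic acid runs under neutral conditions that leave the acid-sensitive dihydrobenzofuran alone.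

Step 9
Reactants: 20 S-{[(2R,3R)-3-(3,5-dimethoxyphenyl)-2-(4-methoxyphenyl)-2,3-dihydro-1-benzofuran-5-yl]methyl} ethanethioate
Product: 21 [(2R,3R)-3-(3,5-dimethoxyphenyl)-2-(4-methoxyphenyl)-2,3-dihydro-1-benzofuran-5-yl]methanethiol
Conditions: K2CO3 (0.3 equiv), degassed MeOH/THF, 0 °C
Reagents that add atoms: none
Why: Base-catalysed methanolysis (transesterification) of the thioester frees the thiol, and exclusion of air prevents disulfide formation.

Step 10
Reactants: 6 racemic {2-[(E)-2-(3,5-dimethoxyphenyl)ethenyl]-4,6-dimethoxyphenyl}(4-methoxyphenyl)methanol; 21 [(2R,3R)-3-(3,5-dimethoxyphenyl)-2-(4-methoxyphenyl)-2,3-dihydro-1-benzofuran-5-yl]methanethiol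
Product: 24 (1S,2S,3S)-1-({[(2R,3R)-3-(3,5-dimethoxyphenyl)-2-(4-methoxyphenyl)-2,3-dihydro-1-benzofuran-5-yl]methyl}sulfanyl)-2-(3,5-dimethoxyphenyl)-4,6-dimethoxy-3-(4-methoxyphenyl)indane, via benzhydryl cation 22 (not isolated), via indan-1-yl cation 23 (not isolated)
Conditions: 3,3′-bis(2,4,6-triisopropylphenyl)-1,1′-binaphthyl-2,2′-diyl N-triflylphosphoramide (10 mol %, of the handedness that gives the (2S,3S)-indane), 21 (1.2 equiv), 5 Å molecular sieves, CH2Cl2, −60 → −30 °C
Reagents that add atoms: none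
Why: Proposed new method: the chiral acid ionises the doubly benzylic carbinol to cation 22, whose cationic carbon, the C3a–C7a π bond of ring A and the E-stilbene bond form a pentadienyl cation that undergoes thermal conrotatory 4π electrocyclisation to indan-1-yl cation 23, which is captured at C1 by the sulfur of 21 with return of a proton to the catalyst. The closest known reaction types are the achiral sulfonic acid-promoted cyclisation with thiol capture of 2-styrylbenzhydrols of exactly this kind and, for the asymmetric induction, chiral Brønsted acid-catalysed dehydrative Nazarov-type electrocyclisations of aryl alkenyl carbinols that run through contact ion pairs. The five-membered ring closes in a cationic 5-endo-trig mode with respect to the stilbene bond, both of whose carbons end up in the ring. C2 and C3 should come out trans because both aryl groups sit on the outside of the pentadienyl termini (E alkene at C2, sterically preferred cation geometry at C3) and conrotation turns outside/outside into trans, while their absolute sense is fixed by the chiral phosphoramide anion that stays paired with the cation through closure and capture; C1 takes sulfur anti to the C2 aryl group and is destroyed in step 12. The step needs ring closure to beat direct thiol capture of 22 and seven-membered Friedel–Crafts attack on the dimethoxyphenyl ring: capture at the strongly stabilised cation 22 is reversible under acid and so drains into 23, and the E geometry keeps that arene away from the cationic carbon. It also needs ionisation of the carbinol in preference to the benzylic C2–O bond of the dihydrobenzofuran in 21, which the far higher stability of 22 and the low temperature secure.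

Step 11
Reactants: 24 the sulfide of step 10
Product: 26 (1S,2S,3S)-1-({[(2R,3R)-3-(3,5-dimethoxyphenyl)-2-(4-methoxyphenyl)-2,3-dihydro-1-benzofuran-5-yl]methyl}sulfonyl)-2-(3,5-dimethoxyphenyl)-4,6-dimethoxy-3-(4-methoxyphenyl)indane, via sulfoxide 25 (not isolated)
Conditions: mCPBA (2.2 equiv), CH2Cl2, 0 → 25 °C
Reagents that add atoms: 3-chloroperoxybenzoic acid, OOC(=O)c1cccc(Cl)c1
Why: Peracid oxidation of a sulfide to the sulfone through the sulfoxide; no alkene is left in the molecule and sulfur is oxidised far faster than the methoxyarenes.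

Step 12
Reactants: 26 the sulfone of step 11
Product: 29 (1E,2S,3S)-1-{[(2R,3R)-3-(3,5-dimethoxyphenyl)-2-(4-methoxyphenyl)-2,3-dihydro-1-benzofuran-5-yl]methylidene}-2-(3,5-dimethoxyphenyl)-4,6-dimethoxy-3-(4-methoxyphenyl)indane, via α-chlorosulfone 27 (not isolated), via episulfone 28 (not isolated)
Conditions: powdered KOH (20 equiv), CCl4/t-BuOH/H2O (5:5:1), 25 → 80 °C
Reagents that add atoms: none
Why: Ramberg–Bäcklund reaction: the benzylic α-sulfonyl carbanion is chlorinated by CCl4, the α′-carbanion closes the episulfone and SO2 is lost stereospecifically; base equilibration before extrusion places the large groups trans, so the E alkene with the aryl group away from the peri C7–H should result, as is known for 2,3-diarylindan-1-yl benzyl sulfones.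

Step 13
Reactants: 29 the octamethyl ether of step 12
Product: 30 (1E,2S,3S)-2-(3,5-dihydroxyphenyl)-1-{[(2R,3R)-3-(3,5-dihydroxyphenyl)-2-(4-hydroxyphenyl)-2,3-dihydro-1-benzofuran-5-yl]methylidene}-3-(4-hydroxyphenyl)indane-4,6-diol
Conditions: BBr3 (1.0 M in CH2Cl2, 20 equiv), CH2Cl2, −78 → 25 °C; then MeOH, H2O, 0 °C
Reagents that add atoms: none
Why: Lewis acid ether cleavage: boron binds each methoxy oxygen and bromide attacks the methyl group by SN2, which spares the secondary benzylic C–O bond of the dihydrobenzofuran (any opening re-closes to the trans ring) and has precedent on both the benzylidene-indane and the diaryl-dihydrobenzofuran motifs.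

**Compound list**

1 | 2-bromo-3,5-dimethoxybenzaldehyde | O=Cc1cc(OC)cc(OC)c1Br | starting material
2 | diethyl (3,5-dimethoxybenzyl)phosphonate | CCOP(=O)(Cc1cc(OC)cc(OC)c1)OCC | starting material
3 | (E)-2-bromo-1-[2-(3,5-dimethoxyphenyl)ethenyl]-3,5-dimethoxybenzene | COc1cc(OC)cc(/C=C/c2cc(OC)cc(OC)c2Br)c1 | intermediate
4 | 4-methoxybenzaldehyde | COc1ccc(C=O)cc1 | starting material
5 | aryllithium (3 with lithium in place of bromine; not isolated) | [Li]c1c(OC)cc(OC)cc1/C=C/c1cc(OC)cc(OC)c1 | intermediate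
6 | racemic {2-[(E)-2-(3,5-dimethoxyphenyl)ethenyl]-4,6-dimethoxyphenyl}(4-methoxyphenyl)methanol | COc1ccc(C(O)c2c(OC)cc(OC)cc2/C=C/c2cc(OC)cc(OC)c2)cc1 | intermediate
7 | 5-bromo-2-hydroxybenzonitrile | N#Cc1cc(Br)ccc1O | starting material
8 | 4-methoxybenzyl chloride | COc1ccc(CCl)cc1 | starting material
9 | 5-bromo-2-[(4-methoxybenzyl)oxy]benzonitrile | COc1ccc(COc2ccc(Br)cc2C#N)cc1 | intermediate
10 | 3,5-dimethoxyphenylmagnesium chloride | COc1cc(OC)cc([Mg]Cl)c1 | starting material
11 | {5-bromo-2-[(4-methoxybenzyl)oxy]phenyl}(3,5-dimethoxyphenyl)methanimine (not isolated) | COc1ccc(COc2ccc(Br)cc2C(=N)c2cc(OC)cc(OC)c2)cc1 | intermediate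
12 | {5-bromo-2-[(4-methoxybenzyl)oxy]phenyl}(3,5-dimethoxyphenyl)methanone hydrazone | COc1ccc(COc2ccc(Br)cc2C(=NN)c2cc(OC)cc(OC)c2)cc1 | intermediate
13 | 4-bromo-2-[diazo(3,5-dimethoxyphenyl)methyl]-1-[(4-methoxybenzyl)oxy]benzene (not isolated) | COc1ccc(COc2ccc(Br)cc2C(=[N+]=[N-])c2cc(OC)cc(OC)c2)cc1 | intermediate
14 | (2S,3R)-5-bromo-3-(3,5-dimethoxyphenyl)-2-(4-methoxyphenyl)-2,3-dihydro-1-benzofuran (cis) | Brc1ccc2c(c1)[C@@H](c1cc(OC)cc(OC)c1)[C@@H](c1ccc(OC)cc1)O2 | intermediate
15 | ring-opened cation: 2-(5-bromo-2-hydroxyphenyl)-2-(3,5-dimethoxyphenyl)-1-(4-methoxyphenyl)ethylium, configuration at the diarylmethine carbon retained (not isolated) | Brc1ccc(O)c(c1)[C@@H](c1cc(OC)cc(OC)c1)[CH+]c1ccc(OC)cc1 | intermediate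
16 | (2R,3R)-5-bromo-3-(3,5-dimethoxyphenyl)-2-(4-methoxyphenyl)-2,3-dihydro-1-benzofuran (trans) | Brc1ccc2c(c1)[C@@H](c1cc(OC)cc(OC)c1)[C@H](c1ccc(OC)cc1)O2 | intermediate
17 | aryllithium (16 with lithium in place of bromine; not isolated) | [Li]c1ccc2c(c1)[C@@H](c1cc(OC)cc(OC)c1)[C@H](c1ccc(OC)cc1)O2 | intermediate
18 | (2R,3R)-3-(3,5-dimethoxyphenyl)-2-(4-methoxyphenyl)-2,3-dihydro-1-benzofuran-5-carbaldehyde (not isolated) | O=Cc1ccc2c(c1)[C@@H](c1cc(OC)cc(OC)c1)[C@H](c1ccc(OC)cc1)O2 | intermediate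
19 | [(2R,3R)-3-(3,5-dimethoxyphenyl)-2-(4-methoxyphenyl)-2,3-dihydro-1-benzofuran-5-yl]methanol | OCc1ccc2c(c1)[C@@H](c1cc(OC)cc(OC)c1)[C@H](c1ccc(OC)cc1)O2 | intermediate
20 | S-{[(2R,3R)-3-(3,5-dimethoxyphenyl)-2-(4-methoxyphenyl)-2,3-dihydro-1-benzofuran-5-yl]methyl} ethanethioate | CC(=O)SCc1ccc2c(c1)[C@@H](c1cc(OC)cc(OC)c1)[C@H](c1ccc(OC)cc1)O2 | intermediate
21 | [(2R,3R)-3-(3,5-dimethoxyphenyl)-2-(4-methoxyphenyl)-2,3-dihydro-1-benzofuran-5-yl]methanethiol | SCc1ccc2c(c1)[C@@H](c1cc(OC)cc(OC)c1)[C@H](c1ccc(OC)cc1)O2 | intermediate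
22 | benzhydryl cation from 6 (not isolated) | COc1ccc([CH+]c2c(OC)cc(OC)cc2/C=C/c2cc(OC)cc(OC)c2)cc1 | intermediate
23 | trans-2-(3,5-dimethoxyphenyl)-4,6-dimethoxy-3-(4-methoxyphenyl)indan-1-yl cation, configured at C2 and C3 as in 24 (not isolated) | COc1ccc([C@H]2c3c(OC)cc(OC)cc3[CH+][C@@H]2c2cc(OC)cc(OC)c2)cc1 | intermediate
24 | (1S,2S,3S)-1-({[(2R,3R)-3-(3,5-dimethoxyphenyl)-2-(4-methoxyphenyl)-2,3-dihydro-1-benzofuran-5-yl]methyl}sulfanyl)-2-(3,5-dimethoxyphenyl)-4,6-dimethoxy-3-(4-methoxyphenyl)indane (expected main C1 epimer) | COc1ccc([C@H]2c3c(OC)cc(OC)cc3[C@@H](SCc3ccc4c(c3)[C@@H](c3cc(OC)cc(OC)c3)[C@H](c3ccc(OC)cc3)O4)[C@@H]2c2cc(OC)cc(OC)c2)cc1 | intermediate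
25 | sulfoxide of 24, sulfur configuration undefined (not isolated) | COc1ccc([C@H]2c3c(OC)cc(OC)cc3[C@@H](S(=O)Cc3ccc4c(c3)[C@@H](c3cc(OC)cc(OC)c3)[C@H](c3ccc(OC)cc3)O4)[C@@H]2c2cc(OC)cc(OC)c2)cc1 | intermediate
26 | (1S,2S,3S)-sulfone of 24 | COc1ccc([C@H]2c3c(OC)cc(OC)cc3[C@@H](S(=O)(=O)Cc3ccc4c(c3)[C@@H](c3cc(OC)cc(OC)c3)[C@H](c3ccc(OC)cc3)O4)[C@@H]2c2cc(OC)cc(OC)c2)cc1 | intermediate
27 | α-chlorosulfone (26 chlorinated at the benzylic CH2; not isolated) | COc1ccc([C@H]2c3c(OC)cc(OC)cc3[C@@H](S(=O)(=O)C(Cl)c3ccc4c(c3)[C@@H](c3cc(OC)cc(OC)c3)[C@H](c3ccc(OC)cc3)O4)[C@@H]2c2cc(OC)cc(OC)c2)cc1 | intermediate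
28 | spiro episulfone (thiirane 1,1-dioxide spanning indane C1 and the benzylic carbon; not isolated) | COc1ccc([C@H]2c3c(OC)cc(OC)cc3C5(C(c3ccc4c(c3)[C@@H](c3cc(OC)cc(OC)c3)[C@H](c3ccc(OC)cc3)O4)S5(=O)=O)[C@@H]2c2cc(OC)cc(OC)c2)cc1 | intermediate
29 | (1E,2S,3S)-1-{[(2R,3R)-3-(3,5-dimethoxyphenyl)-2-(4-methoxyphenyl)-2,3-dihydro-1-benzofuran-5-yl]methylidene}-2-(3,5-dimethoxyphenyl)-4,6-dimethoxy-3-(4-methoxyphenyl)indane | COc1ccc([C@H]2c3c(OC)cc(OC)cc3/C(=C/c3ccc4c(c3)[C@@H](c3cc(OC)cc(OC)c3)[C@H](c3ccc(OC)cc3)O4)[C@@H]2c2cc(OC)cc(OC)c2)cc1 | intermediate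
30 | (1E,2S,3S)-2-(3,5-dihydroxyphenyl)-1-{[(2R,3R)-3-(3,5-dihydroxyphenyl)-2-(4-hydroxyphenyl)-2,3-dihydro-1-benzofuran-5-yl]methylidene}-3-(4-hydroxyphenyl)indane-4,6-diol | Oc1ccc([C@H]2c3c(O)cc(O)cc3/C(=C/c3ccc4c(c3)[C@@H](c3cc(O)cc(O)c3)[C@H](c3ccc(O)cc3)O4)[C@@H]2c2cc(O)cc(O)c2)cc1 | target

**Summary**

Total steps: 13. Longest linear sequence: 11 steps (steps 3–13).

**Steps most likely to fail**

Step 10 (carries the label). The chiral anion may discriminate poorly between the two senses of conrotation, or the benzhydryl sulfide formed by early sulfur capture may not re-ionise under the catalytic acid. The fallback sets out from 6 and comes back at 24, using known chemistry only. 6 is cyclised by CF3CO2H in CH2Cl2 at −30 °C with capture by trifluoroacetate to give the racemic all-trans indan-1-yl trifluoroacetate F1, which K2CO3 in MeOH cleaves to the racemic indan-1-ol F2. Acylation with (1S)-camphanic chloride (Et3N, DMAP, CH2Cl2) gives two diastereomers, the (1S,2S,3S)-indanyl camphanate F3 and the (1R,2R,3R)-indanyl camphanate F4, which are separated by chromatography or crystallisation. F3 is then ionised with BF3·OEt2 in CH2Cl2 at −78 °C in the presence of excess 21; the camphanate leaves as the acid, the thiol captures cation 23 before the ring can reopen, and 24 results with C2 and C3 untouched.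

Step 12. The halogenating medium may chlorinate the electron-rich rings, the base may move the new double bond into the five-membered ring, or the extrusion may give poor geometric control. The fallback sets out from 6 (with aldehyde 18, isolated by aqueous work-up of step 7 before the borohydride is added) and comes back at 29. 6 is cyclised under the conditions of step 10 with 1-phenyl-1H-tetrazole-5-thiol in place of 21 to give the indan-1-yl tetrazolyl sulfide F5, and mCPBA oxidises it to the tetrazolyl sulfone F6. KHMDS in DME at −60 °C with 18 present then gives 29 by Julia–Kocienski olefination, which uses no halogenating agent and only low-temperature base. If some Z isomer forms, iodine-catalysed equilibration to the more stable E isomer would follow.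

Step 13. The long exposure to BBr3 and HBr needed for eight ether cleavages may shift the exocyclic double bond into the ring or add HBr to it. The fallback sets out from 26 and comes back at 30, moving the ether cleavage to a stage without the double bond. BBr3 in CH2Cl2 converts 26 to the octaphenol sulfone F7, and allyl bromide with K2CO3 in DMF gives the octa-allyl ether sulfone F8. Ramberg–Bäcklund extrusion with CBr2F2 and KOH on alumina in t-BuOH/CH2Cl2 passes through the α-bromosulfone F9 and the episulfone F10 to the octa-allyl ether F11 of the target. Pd(PPh3)4 with morpholine in THF at 25 °C then removes the allyl groups under neutral conditions to give 30.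

Steps 6 and 13 both rest on close precedent in this compound class; step 6 ranks just below the three above.

**Further compounds**

F1 | step 10 | racemic (1S*,2S*,3S*)-2-(3,5-dimethoxyphenyl)-4,6-dimethoxy-3-(4-methoxyphenyl)indan-1-yl trifluoroacetate | COc1ccc([C@H]2c3c(OC)cc(OC)cc3[C@@H](OC(=O)C(F)(F)F)[C@@H]2c2cc(OC)cc(OC)c2)cc1
F2 | step 10 | racemic (1S*,2S*,3S*)-2-(3,5-dimethoxyphenyl)-4,6-dimethoxy-3-(4-methoxyphenyl)indan-1-ol | COc1ccc([C@H]2c3c(OC)cc(OC)cc3[C@@H](O)[C@@H]2c2cc(OC)cc(OC)c2)cc1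
F3 | step 10 | (1S,2S,3S)-2-(3,5-dimethoxyphenyl)-4,6-dimethoxy-3-(4-methoxyphenyl)indan-1-yl (1S)-camphanate | COc1ccc([C@H]2c3c(OC)cc(OC)cc3[C@@H](OC(=O)[C@@]56CC[C@@](C)(C(=O)O5)C6(C)C)[C@@H]2c2cc(OC)cc(OC)c2)cc1
F4 | step 10 | (1R,2R,3R)-2-(3,5-dimethoxyphenyl)-4,6-dimethoxy-3-(4-methoxyphenyl)indan-1-yl (1S)-camphanate | COc1ccc([C@@H]2c3c(OC)cc(OC)cc3[C@H](OC(=O)[C@@]56CC[C@@](C)(C(=O)O5)C6(C)C)[C@H]2c2cc(OC)cc(OC)c2)cc1
F5 | step 12 | 5-{[(1S,2S,3S)-2-(3,5-dimethoxyphenyl)-4,6-dimethoxy-3-(4-methoxyphenyl)indan-1-yl]sulfanyl}-1-phenyl-1H-tetrazole | COc1ccc([C@H]2c3c(OC)cc(OC)cc3[C@@H](Sc3nnnn3-c3ccccc3)[C@@H]2c2cc(OC)cc(OC)c2)cc1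
F6 | step 12 | 5-{[(1S,2S,3S)-2-(3,5-dimethoxyphenyl)-4,6-dimethoxy-3-(4-methoxyphenyl)indan-1-yl]sulfonyl}-1-phenyl-1H-tetrazole | COc1ccc([C@H]2c3c(OC)cc(OC)cc3[C@@H](S(=O)(=O)c3nnnn3-c3ccccc3)[C@@H]2c2cc(OC)cc(OC)c2)cc1
F7 | step 13 | octaphenol sulfone (26 with all eight methoxy groups as hydroxy groups) | Oc1ccc([C@H]2c3c(O)cc(O)cc3[C@@H](S(=O)(=O)Cc3ccc4c(c3)[C@@H](c3cc(O)cc(O)c3)[C@H](c3ccc(O)cc3)O4)[C@@H]2c2cc(O)cc(O)c2)cc1
F8 | step 13 | octa-allyl ether sulfone (26 with allyloxy in place of each methoxy group) | C=CCOc1ccc([C@H]2c3c(OCC=C)cc(OCC=C)cc3[C@@H](S(=O)(=O)Cc3ccc4c(c3)[C@@H](c3cc(OCC=C)cc(OCC=C)c3)[C@H](c3ccc(OCC=C)cc3)O4)[C@@H]2c2cc(OCC=C)cc(OCC=C)c2)cc1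
F9 | step 13 | α-bromosulfone of F8 (bromine at the benzylic CH2) | C=CCOc1ccc([C@H]2c3c(OCC=C)cc(OCC=C)cc3[C@@H](S(=O)(=O)C(Br)c3ccc4c(c3)[C@@H](c3cc(OCC=C)cc(OCC=C)c3)[C@H](c3ccc(OCC=C)cc3)O4)[C@@H]2c2cc(OCC=C)cc(OCC=C)c2)cc1
F10 | step 13 | spiro episulfone of the octa-allyl series | C=CCOc1ccc([C@H]2c3c(OCC=C)cc(OCC=C)cc3C5(C(c3ccc4c(c3)[C@@H](c3cc(OCC=C)cc(OCC=C)c3)[C@H](c3ccc(OCC=C)cc3)O4)S5(=O)=O)[C@@H]2c2cc(OCC=C)cc(OCC=C)c2)cc1
F11 | step 13 | octa-allyl ether of 30 | C=CCOc1ccc([C@H]2c3c(OCC=C)cc(OCC=C)cc3/C(=C/c3ccc4c(c3)[C@@H](c3cc(OCC=C)cc(OCC=C)c3)[C@H](c3ccc(OCC=C)cc3)O4)[C@@H]2c2cc(OCC=C)cc(OCC=C)c2)cc1
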